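The six-membered carbocycle (numbered from the ester-bearing C1) is read as a skipped cyclohexa-1,4-diene. The sp3 atoms C3 (carbinol) and C6 (CH2) insulate the enoate C1=C2 from a latent C4=C5 olefin, which is the precursor of the trans-4,5-diol diester. One flask joins two three-carbon pieces, aldehyde 3 (C2–C3–C4, carrying C3 from the chiral pool) and allyl ylide 7 (C5–C6–C1 plus the ester). Wittig olefination makes C1=C2 and ring-closing metathesis makes C4=C5. Hydroxyl-directed epoxidation, C5-selective opening by (S)-3-methylpentanoic acid, orthoester-controlled 3-O-acetylation and a final esterification complete the target.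

Key step: step 4

Assumption: (S)-but-3-ene-1,2-diol, (S)-3-methylpentanoic acid and (R)-2-methylbutanoic acid are taken as commercially available enantiopure materials.

Step 1
Reactants: 1 (S)-but-3-ene-1,2-diol
Product: 2 (S)-3,4-bis[(triethylsilyl)oxy]but-1-ene
Conditions: Et3SiCl, imidazole, CH2Cl2, 0 °C to rt
Reagents that add atoms: chlorotriethylsilane CC[Si](Cl)(CC)CC
Why: Standard silylation of both hydroxyls, which leaves the C–O stereocentre untouched.

Step 2
Reactants: 2 (S)-3,4-bis[(triethylsilyl)oxy]but-1-ene
Product: 3 (S)-2-[(triethylsilyl)oxy]but-3-enal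
Conditions: (COCl)2, DMSO, CH2Cl2, −78 °C; then Et3N, −78 to −40 °C
Reagents that add atoms: none
Why: Under Swern oxidation conditions activated DMSO should cleave and oxidise only the primary triethylsilyl ether, while the low temperature protects the secondary silyl ether, the α-stereocentre and the β,γ-double bond.

Step 3
Reactants: 4 methyl (triphenylphosphoranylidene)acetate; 5 allyl bromide
Product: 7 methyl 2-(triphenylphosphoranylidene)pent-4-enoate, via phosphonium bromide 6 (not isolated)
Conditions: EtOAc, reflux; then aq. NaOH, CH2Cl2, 0 °C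
Reagents that add atoms: none
Why: SN2 C-alkylation of the stabilised ylide followed by deprotonation of the salt should give the α-allyl stabilised ylide.

Step 4
Reactants: 3 (S)-2-[(triethylsilyl)oxy]but-3-enal; 7 methyl 2-(triphenylphosphoranylidene)pent-4-enoate
Product: 9 methyl (3S)-3-[(triethylsilyl)oxy]cyclohexa-1,4-diene-1-carboxylate, via triene ester 8 (not isolated)
Conditions: CH2Cl2, rt; then second-generation Grubbs catalyst (H2IMes)(PCy3)Cl2Ru=CHPh (3 mol%), 1,4-benzoquinone (10 mol%), 40 °C, same flask
Reagents that add atoms: none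
Why: Ylide 7 should add to aldehyde 3 through an oxaphosphetane that collapses to the (E)-trisubstituted enoate 8 (Wittig reaction, forming C1=C2 and expelling Ph3PO); the alkylidene generated from the Grubbs catalyst then joins the two terminal vinyl groups of 8 by ring-closing metathesis, forming C4=C5 and releasing ethylene. The closest known reaction type is the one-pot tandem Wittig olefination/olefin metathesis sequence. The six-membered carbocycle is closed by ring-closing metathesis of the 1,7-diene unit, which requires C3 and C6 to be cis on C1=C2; the E-selectivity of the α-substituted stabilised ylide provides this. No new stereocentre is formed: C3 is carried unchanged from 3, and the base-free olefination limits its epimerisation. The trisubstituted, electron-poor enoate is inert to the catalyst, so only one ring size can form, and benzoquinone suppresses Ru–H-mediated migration of the skipped diene into conjugation and aromatisation.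

Step 5
Reactants: 9 methyl (3S)-3-[(triethylsilyl)oxy]cyclohexa-1,4-diene-1-carboxylate
Product: 10 methyl (3S)-3-hydroxycyclohexa-1,4-diene-1-carboxylate
Conditions: HF·pyridine, pyridine, THF, 0 °C
Reagents that add atoms: none
Why: Fluoride-mediated Si–O cleavage under pyridine-buffered conditions should free the alcohol without acid-catalysed dehydration of the bis-allylic carbinol.

Step 6
Reactants: 10 methyl (3S)-3-hydroxycyclohexa-1,4-diene-1-carboxylate
Product: 11 methyl (3R,4R,5S)-4,5-epoxy-3-hydroxycyclohex-1-ene-1-carboxylate (epoxide cis to the hydroxyl)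
Conditions: VO(acac)2 (cat.), t-BuOOH, CH2Cl2, 0 °C
Reagents that add atoms: tert-butyl hydroperoxide CC(C)(C)OO
Why: VO(acac)2-catalysed hydroxyl-directed epoxidation should deliver oxygen to the electron-rich C4=C5 on the face of the C3 hydroxyl, setting C4 and C5 cis to O3 and leaving the electron-poor enoate untouched.

Step 7
Reactants: 11 methyl (3R,4R,5S)-4,5-epoxy-3-hydroxycyclohex-1-ene-1-carboxylate; 12 (S)-3-methylpentanoic acid
Product: 13 methyl (3R,4R,5R)-3,4-dihydroxy-5-{[(3S)-3-methylpentanoyl]oxy}cyclohex-1-ene-1-carboxylate (methyl 5-O-acylshikimate)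
Conditions: Ti(OiPr)4, CH2Cl2, rt
Reagents that add atoms: none
Why: Ti(OiPr)4-mediated opening of a 2,3-epoxy alcohol: chelation of the C3 alkoxide and the cis epoxide oxygen directs the carboxylate to the distal carbon C5 with inversion (trans-diaxial opening), so O5 becomes trans to O4.

Step 8
Reactants: 13 methyl (3R,4R,5R)-3,4-dihydroxy-5-{[(3S)-3-methylpentanoyl]oxy}cyclohex-1-ene-1-carboxylate
Product: 15 methyl (3R,4S,5R)-3-acetoxy-4-hydroxy-5-{[(3S)-3-methylpentanoyl]oxy}cyclohex-1-ene-1-carboxylate, via cyclic orthoacetate 14 (not isolated)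
Conditions: MeC(OMe)3, PPTS (cat.), CH2Cl2, rt; then 80% aq. AcOH, rt
Reagents that add atoms: trimethyl orthoacetate CC(OC)(OC)OC; water O
Why: The cis-3,4-diol forms a cyclic orthoester whose acid hydrolysis opens kinetically to the ester on the pseudoaxial allylic O3, leaving the equatorial 4-OH free.

Step 9
Reactants: 15 methyl (3R,4S,5R)-3-acetoxy-4-hydroxy-5-{[(3S)-3-methylpentanoyl]oxy}cyclohex-1-ene-1-carboxylate; 16 (R)-2-methylbutanoic acid
Product: 17 methyl (3R,4S,5R)-3-acetoxy-4-{[(2R)-2-methylbutanoyl]oxy}-5-{[(3S)-3-methylpentanoyl]oxy}cyclohex-1-ene-1-carboxylate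
Conditions: N,N′-diisopropylcarbodiimide, DMAP (cat.), CH2Cl2, 0 °C to rt
Reagents that add atoms: none
Why: Steglich esterification of the only free hydroxyl, which touches no stereocentre; the low temperature and catalytic DMAP should limit acetyl migration and α-epimerisation of the acid.

Compound list
1 | (S)-but-3-ene-1,2-diol | OC[C@@H](O)C=C | starting material
2 | (S)-3,4-bis[(triethylsilyl)oxy]but-1-ene | CC[Si](CC)(CC)OC[C@@H](O[Si](CC)(CC)CC)C=C | intermediate
3 | (S)-2-[(triethylsilyl)oxy]but-3-enal | O=C[C@@H](O[Si](CC)(CC)CC)C=C | intermediate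
4 | methyl (triphenylphosphoranylidene)acetate | COC(=O)C=P(c1ccccc1)(c1ccccc1)c1ccccc1 | starting material
5 | allyl bromide | C=CCBr | starting material
6 | (1-methoxy-1-oxopent-4-en-2-yl)triphenylphosphonium bromide | COC(=O)C(CC=C)[P+](c1ccccc1)(c1ccccc1)c1ccccc1.[Br-] | intermediate
7 | methyl 2-(triphenylphosphoranylidene)pent-4-enoate | COC(=O)C(CC=C)=P(c1ccccc1)(c1ccccc1)c1ccccc1 | intermediate
8 | methyl (2E,4S)-2-(prop-2-en-1-yl)-4-[(triethylsilyl)oxy]hexa-2,5-dienoate | COC(=O)/C(CC=C)=C/[C@@H](O[Si](CC)(CC)CC)C=C | intermediate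
9 | methyl (3S)-3-[(triethylsilyl)oxy]cyclohexa-1,4-diene-1-carboxylate | COC(=O)C1=C[C@@H](O[Si](CC)(CC)CC)C=CC1 | intermediate
10 | methyl (3S)-3-hydroxycyclohexa-1,4-diene-1-carboxylate | COC(=O)C1=C[C@@H](O)C=CC1 | intermediate
11 | methyl (3R,4R,5S)-4,5-epoxy-3-hydroxycyclohex-1-ene-1-carboxylate (epoxide cis to OH) | COC(=O)C1=C[C@@H](O)[C@H]2O[C@H]2C1 | intermediate
12 | (S)-3-methylpentanoic acid | CC[C@H](C)CC(=O)O | starting material
13 | methyl (3R,4R,5R)-3,4-dihydroxy-5-{[(3S)-3-methylpentanoyl]oxy}cyclohex-1-ene-1-carboxylate | CC[C@H](C)CC(=O)O[C@@H]1CC(C(=O)OC)=C[C@@H](O)[C@H]1O | intermediate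
14 | 3,4-O-(1-methoxyethylidene) cyclic orthoacetate of 13 (both epimers at the orthoester carbon) | CC[C@H](C)CC(=O)O[C@@H]1CC(C(=O)OC)=C[C@H]2OC(C)(OC)O[C@@H]12 | intermediate
15 | methyl (3R,4S,5R)-3-acetoxy-4-hydroxy-5-{[(3S)-3-methylpentanoyl]oxy}cyclohex-1-ene-1-carboxylate | CC[C@H](C)CC(=O)O[C@@H]1CC(C(=O)OC)=C[C@@H](OC(C)=O)[C@H]1O | intermediate
16 | (R)-2-methylbutanoic acid | CC[C@@H](C)C(=O)O | starting material
17 | methyl (3R,4S,5R)-3-acetoxy-4-{[(2R)-2-methylbutanoyl]oxy}-5-{[(3S)-3-methylpentanoyl]oxy}cyclohex-1-ene-1-carboxylate | CC[C@H](C)CC(=O)O[C@@H]1CC(C(=O)OC)=C[C@@H](OC(C)=O)[C@H]1OC(=O)[C@H](C)CC | target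

Total step count: 9
Longest linear sequence: 8 steps (1 → 2 → 3 → 9 → 10 → 11 → 13 → 15 → 17, that is steps 1, 2 and 4 to 9)

Steps most likely to fail

Step 4. The hindered ylide may olefinate slowly, so that aldehyde 3 epimerises or its double bond moves into conjugation. Residual ylide may also deactivate the metathesis catalyst, or the skipped diene may isomerise and aromatise during ring closure. The fallback sets out from 3 and replaces the Wittig reaction by an aldol/elimination sequence with isolation of the triene. Addition of the lithium enolate of methyl pent-4-enoate (LiN(iPr)2, THF, −78 °C) should give the β-hydroxy ester methyl (4S)-3-hydroxy-2-(prop-2-en-1-yl)-4-[(triethylsilyl)oxy]hex-5-enoate F1. Mesylation and DBU-induced E1cB elimination should give triene 8, now isolated and free of phosphorus. Ring-closing metathesis of purified 8 with the same Grubbs catalyst comes back to the route at 9.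

Step 5. The free bis-allylic alcohol 10 may lose water on traces of acid or on silica and aromatise to methyl benzoate.

Step 7. Carboxylate attack at C4 instead of C5, or migration of the new ester from O5 to O4 under Ti(OiPr)4, would erode the regiocontrol. The fallback sets out from 11 and removes the free hydroxyl before the opening. Acetylation (Ac2O, pyridine) should give the epoxy acetate methyl 3-acetoxy-4,5-epoxycyclohex-1-ene-1-carboxylate (epoxide cis to the acetate) F2. Opening with (S)-3-methylpentanoic acid under Bu4NBr catalysis (toluene, 80 °C) should occur at C5, because C4 is inductively deactivated and more hindered and trans-diaxial opening also favours C5. This comes back to the route at 15 and bypasses 13 and step 8.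

Further compounds
F1 | step 4 | methyl (4S)-3-hydroxy-2-(prop-2-en-1-yl)-4-[(triethylsilyl)oxy]hex-5-enoate (diastereomer mixture at C2 and C3) | COC(=O)C(CC=C)C(O)[C@@H](O[Si](CC)(CC)CC)C=C
F2 | step 7 | methyl 3-acetoxy-4,5-epoxycyclohex-1-ene-1-carboxylate (epoxide cis to the acetate; acetate of 11) | COC(=O)C1=C[C@@H](OC(C)=O)[C@H]2O[C@H]2C1
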